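**Retrosynthetic overview**
1. The last bond is C8–C3 (lactone). It comes from an anodic dehydrogenative coupling of the 5-chloro-7,8-dihydroisochromen-6-one with (S)-6-methyloxane-2,4-dione. C8 follows from C7, and the lactone methine equilibrates.
2. The pyran ring is built by placing one carbon (C1) on the γ-carbon of a 2-chloro-3-alkynylcyclohexenone, followed by 6-endo-dig O-cyclisation onto the alkyne.
3. C4a–C4 comes from Sonogashira coupling of a vinylogous acyl triflate with the (S)-dienyne, which is made from (S)-2-methylbutan-1-ol by Wittig and HWE olefination.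
4. The carbocycle and C7 are bought together in (+)-limonene-1,2-diol. The isopropenyl group is cut down to C=O, the secondary OH is oxidised, and C5 is chlorinated.
5. The δ-lactone comes from ethyl (S)-3-hydroxybutanoate by Claisen condensation and lactonisation. Ring order: carbocycle (bought), lactone (separately), pyran, then union.

Assumption: C3 of the oxanedione ring is a β-dicarbonyl methine that epimerises through its enol, so its (R) configuration is taken as the equilibrium keto form and is not set kinetically.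

Step 1
Reactants: 1 (1S,2S,4R)-limonene-1,2-diol
Product: 4 (3S,4S)-3,4-dihydroxy-4-methylcyclohexan-1-one, via methoxy hydroperoxide 2 (not isolated), via TEMPO ether 3 (not isolated)
Conditions: O3, MeOH, −78 °C; FeSO4·7H2O, TEMPO, −78 °C to rt; mCPBA, rt (one pot)
Reagents that add atoms: TEMPO CC1(C)CCCC(C)(C)N1[O]
Why: Criegee ozonolysis in methanol gives the α-methoxy hydroperoxide, Fe(II) reduction and β-scission expel methyl acetate, and the ring radical is trapped by TEMPO and oxidised by the peracid to the ketone (oxodealkenylation); the tertiary carbinol (future C7, S) and its neighbour are untouched, and the former C4 centre is deliberately destroyed.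

Step 2
Reactants: 4 (3S,4S)-3,4-dihydroxy-4-methylcyclohexan-1-one
Product: 5 (4S)-4-hydroxy-4-methylcyclohexane-1,3-dione
Conditions: IBX, EtOAc, 75 °C
Reagents that add atoms: none
Why: IBX oxidation of a β-hydroxy ketone to the β-diketone proceeds without glycol cleavage and cannot touch the tertiary carbinol, so C7 is kept.

Step 3
Reactants: 5 (4S)-4-hydroxy-4-methylcyclohexane-1,3-dione
Product: 6 (6S)-2-chloro-3,6-dihydroxy-6-methylcyclohex-2-en-1-one (enol of the 2-chloro-1,3-dione)
Conditions: NCS, CH2Cl2, 0 °C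
Reagents that add atoms: N-chlorosuccinimide ClN1C(=O)CCC1=O
Why: Electrophilic α-chlorination of the enolised 1,3-dione occurs at its only doubly activated carbon (future C5), before any alkene is in the molecule.

Step 4
Reactants: 6 (6S)-2-chloro-3,6-dihydroxy-6-methylcyclohex-2-en-1-one
Product: 7 (4S)-2-chloro-4-hydroxy-4-methyl-3-oxocyclohex-1-en-1-yl trifluoromethanesulfonate
Conditions: Tf2O, Et3N, CH2Cl2, −78 °C
Reagents that add atoms: triflic anhydride FC(F)(F)S(=O)(=O)OS(=O)(=O)C(F)(F)F
Why: O-sulfonylation of the vinylogous acid goes to the oxygen remote from the quaternary carbinol, as with 4,4-disubstituted 1,3-diones; the carbonyl next to C7 is also held as the ketone by the OH···O=C hydrogen bond, and the tertiary alcohol is inert at −78 °C.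

Step 5
Reactants: 8 (S)-2-methylbutan-1-ol
Product: 10 (2E,4S)-2,4-dimethylhex-2-enal, via (S)-2-methylbutanal 9 (not isolated)
Conditions: TEMPO (10 mol %), PhI(OAc)2, CH2Cl2, rt; then Ph3P=C(Me)CHO, 40 °C
Reagents that add atoms: 2-(triphenylphosphoranylidene)propanal CC(C=O)=P(c1ccccc1)(c1ccccc1)c1ccccc1
Why: One-pot aminoxyl oxidation and Wittig olefination with a stabilised ylide gives the E-enal and consumes the racemisation-prone α-chiral aldehyde as it forms, so the bought stereocentre is carried through.

Step 6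
Reactants: 10 (2E,4S)-2,4-dimethylhex-2-enal
Product: 12 (3E,5E,7S)-5,7-dimethylnona-3,5-dien-1-yne, via silyl dienyne 11 (not isolated)
Conditions: (EtO)2P(O)CH2C≡CSiMe3, LiHMDS, THF, −78 to 0 °C; then K2CO3 (cat.), MeOH, rt
Reagents that add atoms: diethyl [3-(trimethylsilyl)prop-2-yn-1-yl]phosphonate CCOP(=O)(CC#C[Si](C)(C)C)OCC
Why: Horner–Wadsworth–Emmons olefination with the preformed propargyl phosphonate anion is E-selective and avoids γ-deprotonation of the enal, and methanolysis of the C–Si bond frees the terminal alkyne in the same flask.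

Step 7
Reactants: 7 (4S)-2-chloro-4-hydroxy-4-methyl-3-oxocyclohex-1-en-1-yl trifluoromethanesulfonate; 12 (3E,5E,7S)-5,7-dimethylnona-3,5-dien-1-yne
Product: 13 (6S)-2-chloro-3-[(3E,5E,7S)-5,7-dimethylnona-3,5-dien-1-yn-1-yl]-6-hydroxy-6-methylcyclohex-2-en-1-one
Conditions: PdCl2(PPh3)2 (3 mol %), CuI (5 mol %), iPr2NH, THF, rt
Reagents that add atoms: none
Why: In this Sonogashira coupling the vinylogous acyl triflate undergoes oxidative addition far faster than the α-vinyl chloride, and the free tertiary alcohol and both stereocentres are spectators.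

Step 8
Reactants: 13 (6S)-2-chloro-3-[(3E,5E,7S)-5,7-dimethylnona-3,5-dien-1-yn-1-yl]-6-hydroxy-6-methylcyclohex-2-en-1-one
Product: 16 (7S)-5-chloro-3-[(1E,3E,5S)-3,5-dimethylhepta-1,3-dien-1-yl]-7-hydroxy-7-methyl-7,8-dihydro-6H-isochromen-6-one, via bis-silyl dienol ether 14 (not isolated), via γ-dimethoxymethyl enone 15 (not isolated)
Conditions: TMSOTf, iPr2NEt, CH2Cl2, 0 °C; HC(OMe)3, −78 to −20 °C; then TFA, H2O, AgOTf (5 mol %), THF, rt, dark (one pot)
Reagents that add atoms: trimethyl orthoformate COC(OC)OC; water O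
Why: Only the γ-CH2 (future C8a) can be enolised because C7 is quaternary and C5 carries Cl, so soft enolisation gives the linear silyl dienol ether, which the dimethoxycarbenium ion alkylates at its terminus (vinylogous Mukaiyama-type acetal condensation); hydrolysis then unmasks the formyl group, whose enol oxygen adds 6-endo-dig to the Ag-activated, enone-polarised alkyne (the cycloisomerisation known for 2-alkynyl enals and o-alkynylbenzaldehydes), the transient C8a centre vanishes on enolisation, and C7 is untouched.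

Step 9
Reactants: 17 ethyl (S)-3-hydroxybutanoate
Product: 18 tert-butyl (S)-5-hydroxy-3-oxohexanoate
Conditions: tBuOAc, LDA (3.5 equiv each), THF, −78 to −20 °C; then 1 M HCl
Reagents that add atoms: tert-butyl acetate CC(=O)OC(C)(C)C
Why: Crossed Claisen condensation with excess lithium tert-butyl acetate enolate acylates the enolate with the ester, and the carbinol stereocentre only sits as its alkoxide and is not involved.

Step 10
Reactants: 18 tert-butyl (S)-5-hydroxy-3-oxohexanoate
Product: 19 (S)-6-methyloxane-2,4-dione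
Conditions: TFA, CH2Cl2, rt
Reagents that add atoms: none
Why: Acidolysis of the tert-butyl ester is followed by spontaneous δ-lactonisation through acyl–oxygen bond formation, so the C–O bond at the stereocentre is never broken (retention).

Step 11
Reactants: 16 (7S)-5-chloro-3-[(1E,3E,5S)-3,5-dimethylhepta-1,3-dien-1-yl]-7-hydroxy-7-methyl-7,8-dihydro-6H-isochromen-6-one; 19 (S)-6-methyloxane-2,4-dione
Product: 21 (7S,8S)-5-chloro-3-[(1E,3E,5S)-3,5-dimethylhepta-1,3-dien-1-yl]-7-hydroxy-7-methyl-8-[(3R,6S)-6-methyl-2,4-dioxooxan-3-yl]-7,8-dihydro-6H-isochromen-6-one, via vinylogous oxocarbenium ion 20 (not isolated)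
Conditions: undivided cell, RVC anode, Pt cathode, 2 mA, 2.2 F/mol, (4-BrC6H4)3N (10 mol %), nBu4NBF4 (0.1 M), CH2Cl2/HFIP 3:1, 19 (1.5 equiv), 0 °C, dark
Reagents that add atoms: none
Why: Proposed new method: anodic vinylogous Shono-type dehydrogenative C–C coupling, in which the triarylaminium mediator takes one electron from the push–pull dienol-ether chromophore of 16, the radical cation loses a C8 proton (the only C–H bonds both allylic to the O2–C1=C8a enol ether and parallel to the π system), a second electron transfer gives the vinylogous oxocarbenium ion 20, and the enol of 19 adds through its C3; attack at C1 or through oxygen is reversible in HFIP whereas attack at C8 restores the fully conjugated vinylogous ester, so the C8 adduct accumulates while protons are reduced to H2 at the cathode; the flat cation is approached on the face of the small, hydrogen-bond-donating 7-OH and anti to 7-CH3, which sets (8S) cis to the hydroxyl from the bought C7 centre, and the lactone methine then equilibrates through its enol to the (3R) keto form held by the 7-OH···O=C4 hydrogen bond; the closest known reaction types are Shono oxidation and the electrochemical or DDQ-mediated cross-dehydrogenative coupling of isochromans and allyl or vinyl ethers with 1,3-dicarbonyl compounds, none of which has been shown on an azaphilone-type vinylogous ester or with a β-keto-δ-lactone.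

**Compound list**
1 | (1S,2S,4R)-limonene-1,2-diol | C[C@]1(O)CC[C@@H](C(C)=C)C[C@@H]1O | starting material
2 | (1S,2S,4R)-4-(1-hydroperoxy-1-methoxyethyl)-1-methylcyclohexane-1,2-diol | C[C@]1(O)CC[C@@H](C(C)(OC)OO)C[C@@H]1O | intermediate
3 | (1S,2S)-1-methyl-4-[(2,2,6,6-tetramethylpiperidin-1-yl)oxy]cyclohexane-1,2-diol | C[C@]1(O)CCC(ON2C(C)(C)CCCC2(C)C)C[C@@H]1O | intermediate
4 | (3S,4S)-3,4-dihydroxy-4-methylcyclohexan-1-one | C[C@]1(O)CCC(=O)C[C@@H]1O | intermediate
5 | (4S)-4-hydroxy-4-methylcyclohexane-1,3-dione | C[C@]1(O)CCC(=O)CC1=O | intermediate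
6 | (6S)-2-chloro-3,6-dihydroxy-6-methylcyclohex-2-en-1-one | C[C@]1(O)CCC(O)=C(Cl)C1=O | intermediate
7 | (4S)-2-chloro-4-hydroxy-4-methyl-3-oxocyclohex-1-en-1-yl trifluoromethanesulfonate | C[C@]1(O)CCC(OS(=O)(=O)C(F)(F)F)=C(Cl)C1=O | intermediate
8 | (S)-2-methylbutan-1-ol | CC[C@H](C)CO | starting material
9 | (S)-2-methylbutanal | CC[C@H](C)C=O | intermediate
10 | (2E,4S)-2,4-dimethylhex-2-enal | CC[C@H](C)/C=C(C)/C=O | intermediate
11 | trimethyl[(3E,5E,7S)-5,7-dimethylnona-3,5-dien-1-yn-1-yl]silane | CC[C@H](C)/C=C(C)/C=C/C#C[Si](C)(C)C | intermediate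
12 | (3E,5E,7S)-5,7-dimethylnona-3,5-dien-1-yne | CC[C@H](C)/C=C(C)/C=C/C#C | intermediate
13 | (6S)-2-chloro-3-[(3E,5E,7S)-5,7-dimethylnona-3,5-dien-1-yn-1-yl]-6-hydroxy-6-methylcyclohex-2-en-1-one | CC[C@H](C)/C=C(C)/C=C/C#CC1=C(Cl)C(=O)[C@@](C)(O)CC1 | intermediate
14 | bis(trimethylsilyl) dienol ether of 13 (1,6-bis-silyloxy-2-chloro-3-alkynyl-6-methylcyclohexa-1,3-diene, 6S) | CC[C@H](C)/C=C(C)/C=C/C#CC1=CC[C@](C)(O[Si](C)(C)C)C(O[Si](C)(C)C)=C1Cl | intermediate
15 | (6S)-2-chloro-4-(dimethoxymethyl)-3-[(3E,5E,7S)-5,7-dimethylnona-3,5-dien-1-yn-1-yl]-6-methyl-6-(trimethylsilyloxy)cyclohex-2-en-1-one | CC[C@H](C)/C=C(C)/C=C/C#CC1=C(Cl)C(=O)[C@@](C)(O[Si](C)(C)C)CC1C(OC)OC | intermediate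
16 | (7S)-5-chloro-3-[(1E,3E,5S)-3,5-dimethylhepta-1,3-dien-1-yl]-7-hydroxy-7-methyl-7,8-dihydro-6H-isochromen-6-one | CC[C@H](C)/C=C(C)/C=C/C1=CC2=C(Cl)C(=O)[C@@](C)(O)CC2=CO1 | intermediate
17 | ethyl (S)-3-hydroxybutanoate | CCOC(=O)C[C@H](C)O | starting material
18 | tert-butyl (S)-5-hydroxy-3-oxohexanoate | C[C@H](O)CC(=O)CC(=O)OC(C)(C)C | intermediate
19 | (S)-6-methyloxane-2,4-dione | C[C@H]1CC(=O)CC(=O)O1 | intermediate
20 | (7S)-5-chloro-3-dienyl-7-hydroxy-7-methyl-6-oxo-6,7-dihydroisochromenylium (vinylogous oxocarbenium ion) | CC[C@H](C)/C=C(C)/C=C/C1=CC2=C(Cl)C(=O)[C@@](C)(O)C=C2C=[O+]1 | intermediate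
21 | (7S,8S)-5-chloro-3-[(1E,3E,5S)-3,5-dimethylhepta-1,3-dien-1-yl]-7-hydroxy-7-methyl-8-[(3R,6S)-6-methyl-2,4-dioxooxan-3-yl]-7,8-dihydro-6H-isochromen-6-one | CC[C@H](C)/C=C(C)/C=C/C1=CC2=C(Cl)C(=O)[C@@](C)(O)[C@@H]([C@@H]3C(=O)C[C@H](C)OC3=O)C2=CO1 | target

**Total step count:** 11. **Longest linear sequence:** 7 steps (1 → 4 → 5 → 6 → 7 → 13 → 16 → 21; steps 1, 2, 3, 4, 7, 8, 11).

**Three steps most likely to fail**

Step 11 (the new step).
- Risks: the radical cation is delocalised into the dienyl chain, so proton loss at the 3-methyl or at the allylic side-chain stereocentre could compete. The product could be over-oxidised to the 8-alkylidene compound. The syn-to-OH selectivity is untested.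
- Fallback, from 16 back to 21: stoichiometric DDQ in CH2Cl2/MeOH abstracts hydride from C8 (oxidative C–H cleavage of an allylic/vinylogous ether). Methanol traps the ion as the (7S)-8-methoxy ether F1. Sc(OTf)3- or BF3·OEt2-catalysed SN1 alkylation of the 1,3-dicarbonyl compound 19 with F1 then gives 21 through the same cation, under the same control by C7.

Step 8.
- Risks: three stages are run in one flask, the carbenium ion could attack the α-carbon or the polyene, and cyclisation could go 5-exo.
- Fallback, from 13 back to 16: HC(OMe)3/TsOH converts the enone into the methyl dienol ether F2. Vilsmeier–Haack formylation (POCl3, DMF) at the diene terminus, as practised on steroidal 3-alkoxy-3,5-dienes, gives the formyl dienol ether F3. AgOTf in wet acetone then closes the 6-methoxy pyrylium ring, and water displaces methanol to give 16.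

Step 1.
- Risk: this is a multi-stage radical one-pot on a polar diol, and the yield of the water-soluble ketone is uncertain.
- Fallback, from 1 back to 5, skipping 4 and step 2: ozonolysis with Me2S work-up gives the methyl ketone F4. Baeyer–Villiger oxidation (mCPBA, NaHCO3) with retention gives the acetate F5. K2CO3/MeOH gives the triol F6. Excess IBX in EtOAc oxidises both secondary alcohols to the 1,3-dione 5.

**Further compounds**
F1 | step 11 | (7S)-5-chloro-3-[(1E,3E,5S)-3,5-dimethylhepta-1,3-dien-1-yl]-7-hydroxy-8-methoxy-7-methyl-7,8-dihydro-6H-isochromen-6-one | CC[C@H](C)/C=C(C)/C=C/C1=CC2=C(Cl)C(=O)[C@@](C)(O)C(OC)C2=CO1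
F2 | step 8 | (1S)-3-chloro-4-[(3E,5E,7S)-5,7-dimethylnona-3,5-dien-1-yn-1-yl]-2-methoxy-1-methylcyclohexa-2,4-dien-1-ol | CC[C@H](C)/C=C(C)/C=C/C#CC1=CC[C@](C)(O)C(OC)=C1Cl
F3 | step 8 | (5S)-3-chloro-2-[(3E,5E,7S)-5,7-dimethylnona-3,5-dien-1-yn-1-yl]-5-hydroxy-4-methoxy-5-methylcyclohexa-1,3-diene-1-carbaldehyde | CC[C@H](C)/C=C(C)/C=C/C#CC1=C(C=O)C[C@](C)(O)C(OC)=C1Cl
F4 | step 1 | 1-[(1R,3S,4S)-3,4-dihydroxy-4-methylcyclohexyl]ethan-1-one | C[C@]1(O)CC[C@@H](C(C)=O)C[C@@H]1O
F5 | step 1 | (1R,3S,4S)-3,4-dihydroxy-4-methylcyclohexyl acetate | C[C@]1(O)CC[C@@H](OC(C)=O)C[C@@H]1O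
F6 | step 1 | (1S,2S,4R)-1-methylcyclohexane-1,2,4-triol | C[C@]1(O)CC[C@@H](O)C[C@@H]1O
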